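The chemist who ran these flasks left me a puzzle: Wednesday's run levelled off at a last reading of 37.9% of its starting material, and Tuesday's, with twice the starting material at the same reagent charge, levelled off at a smaller share, a last reading of 25.7%.

common to all: free catalyst 0.00500 M

| charge | starting material | reagent | time |
|---|---|---|---|
| Wednesday's | 0.100 M | 0.300 M |  |
| Friday's | 0.0400 M | 0.240 M |  |
| Tuesday's | 0.200 M | 0.300 M |  |
| Monday's | 0.100 M | 0.900 M |  |
| Thursday's | 0.500 M | 1.50 M | 150 min |

- Wednesday's run (time / min: [product] / M): 6.7: 0.0085; 20: 0.0189; 39: 0.0273; 61: 0.0318; 88: 0.0364; 120: 0.0378; 150: 0.0379
- Friday's run (time / min: [product] / M): 6.7: 0.0022; 20: 0.0078; 39: 0.0121; 61: 0.0145; 88: 0.0183; 120: 0.0195; 150: 0.0198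
- Tuesday's run (time / min: [product] / M): 6.7: 0.0151; 20: 0.0320; 39: 0.0422; 61: 0.0461; 88: 0.0485; 120: 0.0518; 150: 0.0515
- Monday's run (time / min: [product] / M): 6.7: 0.0148; 20: 0.0337; 39: 0.0454; 61: 0.0509; 88: 0.0564; 120: 0.0568; 150: 0.0580

(standard deviation of a reading: 8 × 10⁻⁴ M)

- Overall: starting material + reagent -> product, with free catalyst as catalyst.
- Constant volume, constant temperature.
- Readings of a species count what is bound in complexes too.
- An order is taken over about fifteen percent of the charge, up and down.

1. how the opening rate goes with [reagent] round the charge of the Wednesday's run: the exponent of the rate at two percent of starting material gone to product
2. how the opening rate goes with [starting material] round the charge of the Wednesday's run: the exponent of the rate at two percent of starting material gone to product (one fixed amount of product, the same in the runs compared)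
3. product in the Thursday's run at 150 min, as a share of the starting material charged

My first thought was a catalyst dying by the clock. But a rate in step with starting material, stopped by a clock, gives one share for both charges at one reagent charge, and these two differ. So I supposed that starting material also pairs off with itself, at a rate in its square, while the catalysed route, pseudo-first-order with reagent in excess, takes it at a rate in its first power. Dividing one rate by the other and integrating to the end of the starting material, with reagent and catalyst held at their charges, gives the final share of product: λ times the natural log of one plus 1/λ. The λ that met Wednesday's plateau was 0.222; I called it the even share, the fraction of the starting charge still present when the two routes take it equally fast.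

One number fitted to one plateau proves little. Tuesday's flask had the same reagent and catalyst, so on this supposition its even share had to be half of Wednesday's, 0.111, and that gave 25.6% with no adjusting, close to the reading. But reagent had not been tested. Monday's plateau asked for 0.571, which is 2.57 times Wednesday's for 3.00 times the reagent. So I let the even share grow as reagent over one plus K times reagent, with K = 0.303 /M. Friday's flask then came out at 52.7% against a reading of 49.5%, a miss I could not compute away, so I took my rule to run somewhat high. For Thursday's flask it gave an even share of 0.167 and a final product share of 32.4%, which I took for the share at 150 min. I reckoned no orders of my own.

The forecast, which held that “It looks like catalyst death”, gave 0.63 in reagent, 0.87 in starting material, and 28% for Thursday's flask, lower than my share.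

The simulation gave 0.75 in reagent, 1.0 in starting material, and 30.1% for Thursday's flask.

    free catalyst + reagent ⇌ catalyst-reagent complex, settled at all times (1.380 /M)
    catalyst-reagent complex + starting material → product + free catalyst (9.900 /M/min)
    2 starting material → homo dimer (0.1590 /M/min)
    free catalyst + product → spent catalyst + product (0.5838 /M/min)

Without the path from two starting material to homo dimer, Thursday's flask reached 58.9%, so that path costs it 29 percentage points. Built from these constants and not from Wednesday's 0.222, with reagent and catalyst held at their charges, Thursday's even share is 0.210, and the rule returns 36.8%. Thursday's simulated run without the path from free catalyst and product to spent catalyst gave 36.3%.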